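Ring C of candidone is read as a benzofuran-3-one ring into which one carbon, C3, has been inserted between C2 and C4. The key step adds CH2 enantioselectively across the enol ether double bond of a 3-silyloxy-2-phenylbenzofuran, forming C2–C3 and C3–C4 and two stereocentres in a cis-fused siloxycyclopropane. It exploits the fact that C2, which already carries O1 and the phenyl group, is a flat, electron-rich enol ether carbon in the furan precursor. Fluoride then opens the C2–C4 bond with inversion at C2 to give the six-membered ring C. The precursor, a 3-triethylsilyloxy-4,6-dimethoxy-7-prenyl-2-phenylbenzofuran, comes from a prenylated salicylate by benzylation and anionic cyclisation.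

Key step: step 6

Remark: the silyl group is taken as triethylsilyl instead of tert-butyldimethylsilyl, so that the hindered cyclopropyl silyl ether is cleaved by fluoride at or below 0 °C, where base does not racemise the flavanone; one calibration run on this substrate settles the choice of dipeptide enantiomer.

Step 1
Reactants: 1 methyl 2-hydroxy-4,6-dimethoxybenzoate; 2 3-chloro-3-methylbut-1-yne
Product: 3 methyl 2,4-dimethoxy-6-[(2-methylbut-3-yn-2-yl)oxy]benzoate
Conditions: DBU, CuCl2·2H2O (cat.), MeCN, 0 °C → rt
Reagents that add atoms: none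
Why: Copper-catalysed O-alkylation of a phenol with a tertiary propargylic chloride (substitution through a copper acetylide that ionises to a propargyl cation equivalent) is the standard entry to aryl 1,1-dimethylpropargyl ethers, and 1 offers a single phenol as nucleophile.

Step 2
Reactants: 3 methyl 2,4-dimethoxy-6-[(2-methylbut-3-yn-2-yl)oxy]benzoate
Product: 4 methyl 2,4-dimethoxy-6-[(2-methylbut-3-en-2-yl)oxy]benzoate
Conditions: H2 (1 atm), Pd/CaCO3 poisoned with Pb(OAc)2 (Lindlar catalyst), quinoline, EtOAc, rt
Reagents that add atoms: none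
Why: Lindlar semihydrogenation reduces the terminal alkyne to the alkene and stops there, leaving the aryl ether, the ester and the arene untouched.

Step 3
Reactants: 4 methyl 2,4-dimethoxy-6-[(2-methylbut-3-en-2-yl)oxy]benzoate
Product: 5 methyl 2-hydroxy-4,6-dimethoxy-3-(3-methylbut-2-en-1-yl)benzoate
Conditions: N,N-diethylaniline, 130 °C
Reagents that add atoms: none
Why: In this aromatic Claisen rearrangement the [3,3] shift of the 1,1-dimethylallyl ether can only end at the one free ortho carbon (the other carries the ester), the allyl unit arrives transposed as a prenyl group, and tautomerisation restores the phenol.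

Step 4
Reactants: 5 methyl 2-hydroxy-4,6-dimethoxy-3-(3-methylbut-2-en-1-yl)benzoate; 6 benzyl bromide
Product: 7 methyl 2-(benzyloxy)-4,6-dimethoxy-3-(3-methylbut-2-en-1-yl)benzoate
Conditions: K2CO3, DMF, 60 °C
Reagents that add atoms: none
Why: In this Williamson ether synthesis the phenoxide of 5 is alkylated on oxygen by the reactive benzylic bromide, and the ester and the prenyl alkene are inert to K2CO3.

Step 5
Reactants: 7 methyl 2-(benzyloxy)-4,6-dimethoxy-3-(3-methylbut-2-en-1-yl)benzoate
Product: 9 {[4,6-dimethoxy-7-(3-methylbut-2-en-1-yl)-2-phenyl-1-benzofuran-3-yl]oxy}triethylsilane, via lithium benzofuran-3-olate 8 (not isolated)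
Conditions: LiN(iPr)2 (2.5 equiv), THF, −78 → 0 °C; then Et3SiCl (3 equiv), −78 °C → rt
Reagents that add atoms: chlorotriethylsilane, CC[Si](Cl)(CC)CC
Why: LiN(iPr)2 removes a benzylic OCH2 proton, the carbanion closes onto the neighbouring ester in a 5-exo-trig Claisen-type (Dieckmann-like) acylation, the benzofuranone formed is deprotonated at once to the aromatic 3-oxidobenzofuran 8, and this hard oxyanion is O-silylated by Et3SiCl, so the air-sensitive 2-arylbenzofuranone is never isolated.

Step 6
Reactants: 9 {[4,6-dimethoxy-7-(3-methylbut-2-en-1-yl)-2-phenyl-1-benzofuran-3-yl]oxy}triethylsilane; 10 diiodomethane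
Product: 11 (1aR,6bR)-4,6-dimethoxy-3-(3-methylbut-2-en-1-yl)-1a-phenyl-6b-[(triethylsilyl)oxy]-1a,6b-dihydro-1H-cyclopropa[b][1]benzofuran (cis-fused; CH2 on one face of the five-membered ring, phenyl and silyloxy on the other)
Conditions: Et2Zn (1.25 equiv), N-Boc-Val-Pro-OMe (1.25 equiv; D,D or L,L, the enantiomer chosen for the 1aR,6bR product), CH2I2 (1.25 equiv), CH2Cl2, −40 → 0 °C
Reagents that add atoms: none
Why: Proposed new method: an iodomethylzinc carbenoid bound to the dipeptide transfers CH2 to the furan C2=C3 bond (target C2 and C4) through a concerted, butterfly-type three-centre transition state with loss of zinc iodide, so the two new C–C bonds (target C2–C3 and C3–C4) form on the same face. The closest known reaction is the dipeptide-mediated asymmetric Simmons–Smith cyclopropanation of silyl enol ethers of aryl ketones; a tetrasubstituted enol ether that is part of a benzofuran has not been used. The three-membered ring closes by this concerted [2+1] addition and is necessarily cis-fused to the five-membered ring, giving a 2-oxabicyclo[3.1.0]hexane. Both stereocentres (1aR and 6bR) arise together and are controlled only by the face that the chiral zinc–peptide reagent selects, since the benzofuran is planar and carries no stereocentre. The step needs enantiofacial selectivity, which rests on the ligand alone, and chemoselectivity over the prenyl alkene, which rests on the much higher nucleophilicity of the doubly oxygenated (O1 and OSiEt3) alkene toward the electrophilic carbenoid and on using only a slight excess of reagent.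

Step 7
Reactants: 11 (1aR,6bR)-4,6-dimethoxy-3-(3-methylbut-2-en-1-yl)-1a-phenyl-6b-[(triethylsilyl)oxy]-1a,6b-dihydro-1H-cyclopropa[b][1]benzofuran
Product: 13 candidone [(2S)-5,7-dimethoxy-8-(3-methylbut-2-en-1-yl)-2-phenyl-2,3-dihydro-4H-chromen-4-one], via tetrabutylammonium cyclopropanolate 12 (not isolated)
Conditions: Bu4NF (1.2 equiv), THF–CF3CH2OH (5:1), −20 → 0 °C; pH 7 phosphate buffer
Reagents that add atoms: none
Why: Proposed new method: fluoride removes the silyl group and the cyclopropanolate 12, in a homoenolate-type ring opening driven by strain release and formation of the aryl ketone, should break the fused bond to C2 (benzylic and O1-bearing, the better carbanion) and not the bond to CH2, while trifluoroethanol protonates C2 on the lobe opposite to the departing bond (inversion, as in the base-induced opening of 2-arylcyclopropanols in protic media), so the 1aR centre becomes 2S and the weakly basic trifluoroethoxide left behind spares the flavanone; the closest known reactions are that base-induced cyclopropanol opening and the one-carbon ring expansion of cyclic silyl enol ethers through siloxycyclopropanes, neither shown for a fused bond with stereospecific protonation.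

Compound list
1 | methyl 2-hydroxy-4,6-dimethoxybenzoate | COC(=O)c1c(O)cc(OC)cc1OC | starting material
2 | 3-chloro-3-methylbut-1-yne | CC(C)(Cl)C#C | starting material
3 | methyl 2,4-dimethoxy-6-[(2-methylbut-3-yn-2-yl)oxy]benzoate | COC(=O)c1c(OC(C)(C)C#C)cc(OC)cc1OC | intermediate
4 | methyl 2,4-dimethoxy-6-[(2-methylbut-3-en-2-yl)oxy]benzoate | COC(=O)c1c(OC(C)(C)C=C)cc(OC)cc1OC | intermediate
5 | methyl 2-hydroxy-4,6-dimethoxy-3-(3-methylbut-2-en-1-yl)benzoate | COC(=O)c1c(O)c(CC=C(C)C)c(OC)cc1OC | intermediate
6 | benzyl bromide | BrCc1ccccc1 | starting material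
7 | methyl 2-(benzyloxy)-4,6-dimethoxy-3-(3-methylbut-2-en-1-yl)benzoate | COC(=O)c1c(OCc2ccccc2)c(CC=C(C)C)c(OC)cc1OC | intermediate
8 | lithium 4,6-dimethoxy-7-(3-methylbut-2-en-1-yl)-2-phenyl-1-benzofuran-3-olate (not isolated) | [Li+].[O-]c1c(-c2ccccc2)oc2c(CC=C(C)C)c(OC)cc(OC)c12 | intermediate
9 | {[4,6-dimethoxy-7-(3-methylbut-2-en-1-yl)-2-phenyl-1-benzofuran-3-yl]oxy}triethylsilane | CC[Si](CC)(CC)Oc1c(-c2ccccc2)oc2c(CC=C(C)C)c(OC)cc(OC)c12 | intermediate
10 | diiodomethane | ICI | starting material
11 | (1aR,6bR)-4,6-dimethoxy-3-(3-methylbut-2-en-1-yl)-1a-phenyl-6b-[(triethylsilyl)oxy]-1a,6b-dihydro-1H-cyclopropa[b][1]benzofuran | COc1cc(OC)c2c(c1CC=C(C)C)O[C@@]1(c3ccccc3)C[C@@]21O[Si](CC)(CC)CC | intermediate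
12 | tetrabutylammonium (1aR,6bR)-4,6-dimethoxy-3-(3-methylbut-2-en-1-yl)-1a-phenyl-1a,6b-dihydro-1H-cyclopropa[b][1]benzofuran-6b-olate (not isolated) | COc1cc(OC)c2c(c1CC=C(C)C)O[C@@]1(c3ccccc3)C[C@@]21[O-].CCCC[N+](CCCC)(CCCC)CCCC | intermediate
13 | candidone, (2S)-5,7-dimethoxy-8-(3-methylbut-2-en-1-yl)-2-phenyl-2,3-dihydro-4H-chromen-4-one | COc1cc(OC)c2c(c1CC=C(C)C)O[C@H](c1ccccc1)CC2=O | target

Total steps: 7. Longest linear sequence: 7 steps (1 → 13).

Steps most likely to fail

1. Step 6 (proposed new method). Methylene transfer to the hindered, partly aromatic tetrasubstituted alkene may be slow. If more carbenoid is then needed, the prenyl alkene may be cyclopropanated as well. The ligand may also discriminate the two faces poorly on a substrate outside its known range. Fallback with known chemistry, setting out from 5 and coming back at 13: a crossed Claisen condensation of 5 with the lithium enolate of tert-butyl acetate (LiN(iPr)2, THF, −78 → 0 °C, excess enolate to allow for the phenol) should give tert-butyl 3-[2-hydroxy-4,6-dimethoxy-3-(3-methylbut-2-en-1-yl)phenyl]-3-oxopropanoate F1. Knoevenagel condensation with benzaldehyde (piperidine, AcOH, benzene, molecular sieves) should give tert-butyl 2-[2-hydroxy-4,6-dimethoxy-3-(3-methylbut-2-en-1-yl)benzoyl]-3-phenylprop-2-enoate F2. A cinchona-alkaloid-derived bifunctional thiourea (10 mol %, toluene, −25 °C) should then catalyse the enantioselective intramolecular oxa-Michael addition of the phenol to the activated alkene and give tert-butyl (2S)-5,7-dimethoxy-8-(3-methylbut-2-en-1-yl)-4-oxo-2-phenyl-3,4-dihydro-2H-chromene-3-carboxylate F3 (C3 labile, keto and enol forms); the pseudoenantiomeric catalyst is taken if the first one leads to the 2R series. Brief treatment with TsOH in toluene at 80 °C removes the tert-butyl ester with loss of CO2 and arrives at 13.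

2. Step 7 (proposed new method). The cyclopropanolate may open toward CH2 and give a 2-methylbenzofuranone. Protonation at C2 may be only partly stereospecific if some front-side delivery occurs. The flavanone may racemise by base-induced ring opening to the chalcone phenoxide and reclosure. Fallback with known chemistry, setting out from 11 and coming back at 13: the iron-mediated oxidative ring expansion of siloxycyclopropanes (FeCl3, DMF, 0 °C → rt) should cleave the same fused bond through the alkoxy radical and trap the C2 radical as 2-chloro-5,7-dimethoxy-8-(3-methylbut-2-en-1-yl)-2-phenyl-2,3-dihydro-4H-chromen-4-one F4, which is not isolated but treated with NaOAc in MeOH to lose HCl and give 5,7-dimethoxy-8-(3-methylbut-2-en-1-yl)-2-phenyl-4H-chromen-4-one F5. Copper hydride-catalysed asymmetric conjugate reduction of this flavone (Cu(OAc)2, a chiral bisphosphine such as DTBM-SEGPHOS in the hand that gives 2S, (EtO)2MeSiH, t-BuOH, toluene, 0 °C) then leads to 13. In this fallback C2 is set by the reduction and not by the cyclopropanation, and the isolated prenyl alkene should not be touched by the copper hydride.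

3. Step 5. A [1,2]-Wittig shift of the α-benzyloxy carbanion, or deprotonation at the benzylic and allylic prenyl CH2, may outrun ring closure, and the silyl enol ether may be partly hydrolysed on isolation. Fallback setting out from 5 and coming back at 9: O-alkylation of 5 with methyl 2-bromo-2-phenylacetate (K2CO3, DMF, 50 °C) should give methyl 2-(2-methoxy-2-oxo-1-phenylethoxy)-4,6-dimethoxy-3-(3-methylbut-2-en-1-yl)benzoate F6, whose ester-stabilised anion cannot undergo the Wittig shift. Dieckmann cyclisation (LiN(SiMe3)2, THF, −78 → 0 °C) should give methyl 4,6-dimethoxy-7-(3-methylbut-2-en-1-yl)-3-oxo-2-phenyl-2,3-dihydro-1-benzofuran-2-carboxylate F7. Krapcho dealkoxycarbonylation (LiCl, wet DMSO, 130 °C) should give 4,6-dimethoxy-7-(3-methylbut-2-en-1-yl)-2-phenyl-1-benzofuran-3(2H)-one F8, and silylation under argon (Et3SiCl, Et3N, DMF, rt) leads back to 9.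

Further compounds
F1 | step 6 | tert-butyl 3-[2-hydroxy-4,6-dimethoxy-3-(3-methylbut-2-en-1-yl)phenyl]-3-oxopropanoate | CC(C)(C)OC(=O)CC(=O)c1c(O)c(CC=C(C)C)c(OC)cc1OC
F2 | step 6 | tert-butyl 2-[2-hydroxy-4,6-dimethoxy-3-(3-methylbut-2-en-1-yl)benzoyl]-3-phenylprop-2-enoate (alkene geometry not fixed) | CC(C)(C)OC(=O)C(=Cc1ccccc1)C(=O)c1c(O)c(CC=C(C)C)c(OC)cc1OC
F3 | step 6 | tert-butyl (2S)-5,7-dimethoxy-8-(3-methylbut-2-en-1-yl)-4-oxo-2-phenyl-3,4-dihydro-2H-chromene-3-carboxylate (C3 labile) | COc1cc(OC)c2c(c1CC=C(C)C)O[C@H](c1ccccc1)C(C(=O)OC(C)(C)C)C2=O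
F4 | step 7 | 2-chloro-5,7-dimethoxy-8-(3-methylbut-2-en-1-yl)-2-phenyl-2,3-dihydro-4H-chromen-4-one (racemic, not isolated) | COc1cc(OC)c2c(c1CC=C(C)C)OC(Cl)(c1ccccc1)CC2=O
F5 | step 7 | 5,7-dimethoxy-8-(3-methylbut-2-en-1-yl)-2-phenyl-4H-chromen-4-one | COc1cc(OC)c2c(c1CC=C(C)C)oc(-c1ccccc1)cc2=O
F6 | step 5 | methyl 2-(2-methoxy-2-oxo-1-phenylethoxy)-4,6-dimethoxy-3-(3-methylbut-2-en-1-yl)benzoate (racemic) | COC(=O)C(Oc1c(CC=C(C)C)c(OC)cc(OC)c1C(=O)OC)c1ccccc1
F7 | step 5 | methyl 4,6-dimethoxy-7-(3-methylbut-2-en-1-yl)-3-oxo-2-phenyl-2,3-dihydro-1-benzofuran-2-carboxylate (racemic) | COC(=O)C1(c2ccccc2)Oc2c(CC=C(C)C)c(OC)cc(OC)c2C1=O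
F8 | step 5 | 4,6-dimethoxy-7-(3-methylbut-2-en-1-yl)-2-phenyl-1-benzofuran-3(2H)-one (racemic) | COc1cc(OC)c2c(c1CC=C(C)C)OC(c1ccccc1)C2=O
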